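**Retrosynthetic overview**
1. Target 27 ⇐ tetrasilyl ether 26 (global desilylation) ⇐ one-flask three-component union at C9: ring-A alkyne 21 (C11) + polyenyl 1,1-dibromide 15 (C28) + dimethylzinc 22, forming first C8–C9, then C9–CH3.
2. Enabling feature: C9 is the trisubstituted terminus of the C9=C10 double bond (it carries CH3-19 and C8) and lies next to the E-C7=C8 alkene on the fully substituted carbinol C6 of the trihydroxycyclohexane ring; C9 can therefore come from a CBr2 linchpin and C7=C8 from an ethynyl group on C6 by syn-hydrometalation.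
3. 15 ⇐ C27 aldehyde 14 (dibromo-olefination) ⇐ C25 aldehyde 11 (two-carbon HWE extension) ⇐ C15 phosphonate 8 + C10-dialdehyde 9; 8 ⇐ enol triflate 4 + enyne phosphonate 7 (Sonogashira).
4. 21 ⇐ α-hydroxylation (sets C5) and chelation-controlled ethynylation (sets C6) of the actinol silyl ether 2; C3 and C3' both come from (4R,6R)-actinol 1 through the common silyl ether 2.
5. Ring order: no ring is formed in the route; both six-membered carbocycles are taken intact from 1.

Key step: step 14

Remark: carotenoid numbering is used (C1–C6 = trihydroxy ring, primed locants = acetylenic half). (4R,6R)-Actinol 1 and the C10-dialdehyde 9 are taken as purchasable carotenoid building blocks; all polyene steps are run under argon with exclusion of light.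

Step 1
Reactants: 1 (4R,6R)-4-hydroxy-2,2,6-trimethylcyclohexan-1-one
Product: 2 (4R,6R)-4-[(tert-butyldimethylsilyl)oxy]-2,2,6-trimethylcyclohexan-1-one
Conditions: TBSCl, imidazole, DMF, rt
Reagents that add atoms: tert-butyldimethylsilyl chloride, CC(C)(C)[Si](C)(C)Cl
Why: Imidazole-mediated silylation of the secondary alcohol; the C4 stereocentre is carried through unchanged and the ketone is untouched.

Step 2
Reactants: 2 (4R,6R)-4-[(tert-butyldimethylsilyl)oxy]-2,2,6-trimethylcyclohexan-1-one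
Product: 4 (4R)-4-[(tert-butyldimethylsilyl)oxy]-2,6,6-trimethylcyclohex-1-en-1-yl trifluoromethanesulfonate, via lithium enolate 3 (not isolated)
Conditions: LDA, THF, −78 °C; then PhNTf2, −78 → 0 °C
Reagents that add atoms: N-phenylbis(trifluoromethanesulfonimide), O=S(=O)(N(c1ccccc1)S(=O)(=O)C(F)(F)F)C(F)(F)F
Why: Enolate O-triflation; C2 is quaternary, so only C6–H can be removed and a single enol triflate should form, the C6 stereocentre being erased on purpose while C4 (R) stays.

Step 3
Reactants: 5 (2E)-3-methylpent-2-en-4-yn-1-ol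
Product: 6 (3E)-5-bromo-3-methylpent-3-en-1-yne
Conditions: PBr3 (0.4 equiv), pyridine (cat.), Et2O, −10 → 0 °C
Reagents that add atoms: phosphorus tribromide, BrP(Br)Br
Why: PBr3 bromination of a primary allylic alcohol (SN2 on the phosphite ester); the conjugated primary E-bromide is the stable allylic isomer.

Step 4
Reactants: 6 (3E)-5-bromo-3-methylpent-3-en-1-yne
Product: 7 diethyl [(2E)-3-methylpent-2-en-4-yn-1-yl]phosphonate
Conditions: P(OEt)3, neat, 90 °C
Reagents that add atoms: triethyl phosphite, CCOP(OCC)OCC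
Why: Michaelis–Arbuzov reaction of a reactive primary allylic bromide; the alkene geometry and the terminal alkyne take no part.

Step 5
Reactants: 4 (4R)-4-[(tert-butyldimethylsilyl)oxy]-2,6,6-trimethylcyclohex-1-en-1-yl trifluoromethanesulfonate; 7 diethyl [(2E)-3-methylpent-2-en-4-yn-1-yl]phosphonate
Product: 8 diethyl {(2E)-5-[(4R)-4-[(tert-butyldimethylsilyl)oxy]-2,6,6-trimethylcyclohex-1-en-1-yl]-3-methylpent-2-en-4-yn-1-yl}phosphonate (C15 phosphonate)
Conditions: Pd(PPh3)4 (5 mol%), CuI (10 mol%), iPr2NH, DMF, rt → 50 °C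
Reagents that add atoms: none
Why: Sonogashira coupling of an enol triflate with a terminal alkyne forms the C6'–C7' bond; the amine base does not deprotonate the phosphonate and the E-alkene is not involved.

Step 6
Reactants: 8 C15 phosphonate; 9 (2E,4E,6E)-2,7-dimethylocta-2,4,6-trienedial (3 equiv)
Product: 11 (2E,4E,6E,8E,10E)-13-[(4R)-4-[(tert-butyldimethylsilyl)oxy]-2,6,6-trimethylcyclohex-1-en-1-yl]-2,7,11-trimethyltrideca-2,4,6,8,10-pentaen-12-ynal (C25 aldehyde), via potassium phosphonate carbanion 10 (not isolated)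
Conditions: KHMDS, THF, −78 °C; then added slowly to 9, THF, −78 → −20 °C
Reagents that add atoms: none
Why: Horner–Wadsworth–Emmons olefination of an α-branched enal by an allylic phosphonate carbanion should give the E C11'=C12' bond; the excess of symmetrical 9 holds the reaction at mono-olefination and the low temperature limits E/Z scrambling of the carbanion.

Step 7
Reactants: 11 C25 aldehyde; 12 diethyl {2-[methoxy(methyl)amino]-2-oxoethyl}phosphonate
Product: 13 (2E,4E,6E,8E,10E,12E)-15-[(4R)-4-[(tert-butyldimethylsilyl)oxy]-2,6,6-trimethylcyclohex-1-en-1-yl]-N-methoxy-N,4,9,13-tetramethylpentadeca-2,4,6,8,10,12-hexaen-14-ynamide (C27 Weinreb amide)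
Conditions: LiCl, DBU, MeCN/THF, rt
Reagents that add atoms: none
Why: Masamune–Roush variant of the HWE reaction with a stabilised phosphonate gives the E C11=C12 bond under mild base, and the amide product cannot be homologated further.

Step 8
Reactants: 13 C27 Weinreb amide
Product: 14 (2E,4E,6E,8E,10E,12E)-15-[(4R)-4-[(tert-butyldimethylsilyl)oxy]-2,6,6-trimethylcyclohex-1-en-1-yl]-4,9,13-trimethylpentadeca-2,4,6,8,10,12-hexaen-14-ynal (C27 aldehyde)
Conditions: DIBAL-H, THF, −78 °C; Rochelle salt work-up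
Reagents that add atoms: none
Why: Hydride reduction of a Weinreb amide stops at the aldehyde because the chelated tetrahedral intermediate survives until work-up; silyl ether, alkyne and polyene are inert at −78 °C.

Step 9
Reactants: 14 C27 aldehyde
Product: 15 tert-butyl({(1R)-4-[(3E,5E,7E,9E,11E,13E)-16,16-dibromo-3,7,12-trimethylhexadeca-3,5,7,9,11,13,15-heptaen-1-yn-1-yl]-3,5,5-trimethylcyclohex-3-en-1-yl}oxy)dimethylsilane (C28 1,1-dibromide; CBr2 = C9)
Conditions: CBr4, PPh3, Zn dust, CH2Cl2, rt (ylide pre-formed); then 14, 0 °C → rt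
Reagents that add atoms: carbon tetrabromide, BrC(Br)(Br)Br
Why: Ramirez dibromo-olefination (first stage of the Corey–Fuchs sequence) installs C9 as a CBr2 group by a Wittig-type reaction; zinc keeps bromophosphonium species away from the silyl ether and the polyene.

Step 10
Reactants: 2 (4R,6R)-4-[(tert-butyldimethylsilyl)oxy]-2,2,6-trimethylcyclohexan-1-one
Product: 16 {[(4R)-4-[(tert-butyldimethylsilyl)oxy]-2,6,6-trimethylcyclohex-1-en-1-yl]oxy}trimethylsilane
Conditions: TMSOTf, Et3N, CH2Cl2, 0 °C → rt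
Reagents that add atoms: trimethylsilyl trifluoromethanesulfonate, C[Si](C)(C)OS(=O)(=O)C(F)(F)F
Why: Soft enolisation with a silyl triflate and a tertiary amine: O-silylation of the carbonyl and loss of the only α-hydrogen (C6–H; C2 is quaternary) gives the single, tetrasubstituted silyl enol ether, and the TBS ether and C4 are untouched.

Step 11
Reactants: 16 silyl enol ether
Product: 18 (2S,4S)-4-[(tert-butyldimethylsilyl)oxy]-2-hydroxy-2,6,6-trimethylcyclohexan-1-one, via silyloxy ketone 17 (not isolated)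
Conditions: mCPBA, NaHCO3, CH2Cl2, −20 → 0 °C; then K2CO3, MeOH, 0 °C
Reagents that add atoms: 3-chloroperoxybenzoic acid, OOC(=O)c1cccc(Cl)c1
Why: Rubottom oxidation: the peracid should epoxidise the enol ether on the face opposite the pseudoaxial C1 methyl of the half-chair with C3–OTBS pseudoequatorial, that is syn to the silyloxy group, so that after 1,4-silyl migration and methanolysis the new C5–O bond is cis to C3–O (2S in 18).

Step 12
Reactants: 18 α-hydroxy ketone; 19 ethynylmagnesium bromide (4 equiv)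
Product: 20 (1S,2R,5S)-5-[(tert-butyldimethylsilyl)oxy]-2-ethynyl-1,3,3-trimethylcyclohexane-1,2-diol
Conditions: HC≡CMgBr, THF, 0 °C → rt; sat. NH4Cl
Reagents that add atoms: none
Why: Chelation-controlled Grignard 1,2-addition to the non-enolisable ketol: the magnesium alkoxide at C5 chelates C6=O and holds C5–O equatorial, so the C5 and C1 methyl groups are both axial on one face and the small acetylide should add axially from the other, placing the ethynyl group cis to C5–OH (trans-5,6-diol; C6 is R in 20 and becomes S by priority change once the alkyne is an alkene).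

Step 13
Reactants: 20 ethynyl diol
Product: 21 tert-butyl({(1S,3S,4R)-4-ethynyl-3,5,5-trimethyl-3,4-bis[(trimethylsilyl)oxy]cyclohexyl}oxy)dimethylsilane
Conditions: TMSOTf, 2,6-lutidine, CH2Cl2, −78 → 0 °C
Reagents that add atoms: trimethylsilyl trifluoromethanesulfonate, C[Si](C)(C)OS(=O)(=O)C(F)(F)F
Why: Silyl triflate with a hindered base silylates both tertiary alcohols, which must be masked before the zirconium hydride and organozinc reagents; no stereocentre is involved.

Step 14
Reactants: 21 ring-A alkyne (1.3 equiv); 15 C28 1,1-dibromide; 22 dimethylzinc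
Product: 26 3,3'-bis-O-(tert-butyldimethylsilyl)-5,6-bis-O-(trimethylsilyl) ether of (3S,5S,6S,3'R)-7',8'-didehydro-5,6-dihydro-β,β-carotene-3,5,6,3'-tetrol, via alkenylzirconocene chloride 23 (not isolated), via alkenylzinc bromide 24 (not isolated), via 9-bromo-19-nor diene 25 (not isolated)
Conditions: Cp2Zr(H)Cl (1.2 equiv), THF, 23 °C; ZnBr2, 0 °C; then 15, Pd(DPEphos)Cl2 (5 mol%), 0 → 23 °C; then Me2Zn (2 equiv), Pd(PtBu3)2 (5 mol%), 23 °C
Reagents that add atoms: none
Why: Syn-hydrozirconation of the terminal alkyne of 21 puts zirconium on C8 and fixes E-C7=C8, and transmetalation gives the alkenylzinc 24. Pd(0) then inserts into the C–Br bond of 15 that is trans to the polyenyl chain (the cis bond is shielded by C11), alkenyl transfer and reductive elimination form C8–C9 with retention on both partners to give the (9Z)-bromodiene 25, and the remaining C–Br bond is methylated by Me2Zn under Pd(PtBu3)2, whose fast transmetalation and reductive elimination should keep the dienylpalladium species from isomerising, so that C9–CH3 forms with retention and C9=C10 is E. The closest known reaction type is the Negishi tandem of trans-selective alkenylation and stereoretentive methylation of 1,1-dibromo-1-alkenes, which gives (1E)-2-methyl-1,3-dienes. No ring is closed and no stereocentre is created; C3, C5, C6 and C3' are spectators. The step needs site selectivity between the two C–Br bonds (secured by their steric difference), retention in the methylation (secured by the bulky phosphine) and chemoselectivity of the zirconium hydride (secured by consuming it with the slight excess of 21 before 15 is added). In one flask it should complete the C40 skeleton, fix two double-bond geometries and install C19.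

Step 15
Reactants: 26 tetrasilyl ether
Product: 27 (3S,5S,6S,3'R)-7',8'-didehydro-5,6-dihydro-β,β-carotene-3,5,6,3'-tetrol
Conditions: TBAF, AcOH (buffer), THF, 0 °C → rt
Reagents that add atoms: none
Why: Fluoride-mediated cleavage of all four silyl ethers under buffered, non-acidic conditions, which the tertiary allylic C6 carbinol and the polyene should tolerate; no stereocentre is affected.

**Compound list**
1 | (4R,6R)-4-hydroxy-2,2,6-trimethylcyclohexan-1-one (actinol) | O=C1C(C)(C)C[C@H](O)C[C@H]1C | starting material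
2 | (4R,6R)-4-[(tert-butyldimethylsilyl)oxy]-2,2,6-trimethylcyclohexan-1-one | O=C1C(C)(C)C[C@H](O[Si](C)(C)C(C)(C)C)C[C@H]1C | intermediate
3 | lithium (4R)-4-[(tert-butyldimethylsilyl)oxy]-2,6,6-trimethylcyclohex-1-en-1-olate | [Li+].CC1=C([O-])C(C)(C)C[C@H](O[Si](C)(C)C(C)(C)C)C1 | intermediate
4 | (4R)-4-[(tert-butyldimethylsilyl)oxy]-2,6,6-trimethylcyclohex-1-en-1-yl trifluoromethanesulfonate | CC1=C(OS(=O)(=O)C(F)(F)F)C(C)(C)C[C@H](O[Si](C)(C)C(C)(C)C)C1 | intermediate
5 | (2E)-3-methylpent-2-en-4-yn-1-ol | C#C/C(C)=C/CO | starting material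
6 | (3E)-5-bromo-3-methylpent-3-en-1-yne | C#C/C(C)=C/CBr | intermediate
7 | diethyl [(2E)-3-methylpent-2-en-4-yn-1-yl]phosphonate | C#C/C(C)=C/CP(=O)(OCC)OCC | intermediate
8 | diethyl {(2E)-5-[(4R)-4-[(tert-butyldimethylsilyl)oxy]-2,6,6-trimethylcyclohex-1-en-1-yl]-3-methylpent-2-en-4-yn-1-yl}phosphonate | CC1=C(C#C/C(C)=C/CP(=O)(OCC)OCC)C(C)(C)C[C@H](O[Si](C)(C)C(C)(C)C)C1 | intermediate
9 | (2E,4E,6E)-2,7-dimethylocta-2,4,6-trienedial | O=C/C(C)=C/C=C/C=C(C)/C=O | starting material
10 | potassium salt of the α-phosphonyl carbanion of 8 | [K+].CC1=C(C#C/C(C)=C/[CH-]P(=O)(OCC)OCC)C(C)(C)C[C@H](O[Si](C)(C)C(C)(C)C)C1 | intermediate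
11 | (2E,4E,6E,8E,10E)-13-[(4R)-4-[(tert-butyldimethylsilyl)oxy]-2,6,6-trimethylcyclohex-1-en-1-yl]-2,7,11-trimethyltrideca-2,4,6,8,10-pentaen-12-ynal | CC1=C(C#C/C(C)=C/C=C/C(C)=C/C=C/C=C(C)/C=O)C(C)(C)C[C@H](O[Si](C)(C)C(C)(C)C)C1 | intermediate
12 | diethyl {2-[methoxy(methyl)amino]-2-oxoethyl}phosphonate | CCOP(=O)(CC(=O)N(C)OC)OCC | starting material
13 | (2E,4E,6E,8E,10E,12E)-15-[(4R)-4-[(tert-butyldimethylsilyl)oxy]-2,6,6-trimethylcyclohex-1-en-1-yl]-N-methoxy-N,4,9,13-tetramethylpentadeca-2,4,6,8,10,12-hexaen-14-ynamide | CC1=C(C#C/C(C)=C/C=C/C(C)=C/C=C/C=C(C)/C=C/C(=O)N(C)OC)C(C)(C)C[C@H](O[Si](C)(C)C(C)(C)C)C1 | intermediate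
14 | (2E,4E,6E,8E,10E,12E)-15-[(4R)-4-[(tert-butyldimethylsilyl)oxy]-2,6,6-trimethylcyclohex-1-en-1-yl]-4,9,13-trimethylpentadeca-2,4,6,8,10,12-hexaen-14-ynal | CC1=C(C#C/C(C)=C/C=C/C(C)=C/C=C/C=C(C)/C=C/C=O)C(C)(C)C[C@H](O[Si](C)(C)C(C)(C)C)C1 | intermediate
15 | tert-butyl({(1R)-4-[(3E,5E,7E,9E,11E,13E)-16,16-dibromo-3,7,12-trimethylhexadeca-3,5,7,9,11,13,15-heptaen-1-yn-1-yl]-3,5,5-trimethylcyclohex-3-en-1-yl}oxy)dimethylsilane | CC1=C(C#C/C(C)=C/C=C/C(C)=C/C=C/C=C(C)/C=C/C=C(Br)Br)C(C)(C)C[C@H](O[Si](C)(C)C(C)(C)C)C1 | intermediate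
16 | {[(4R)-4-[(tert-butyldimethylsilyl)oxy]-2,6,6-trimethylcyclohex-1-en-1-yl]oxy}trimethylsilane | CC1=C(O[Si](C)(C)C)C(C)(C)C[C@H](O[Si](C)(C)C(C)(C)C)C1 | intermediate
17 | (2S,4S)-4-[(tert-butyldimethylsilyl)oxy]-2,6,6-trimethyl-2-[(trimethylsilyl)oxy]cyclohexan-1-one | O=C1C(C)(C)C[C@H](O[Si](C)(C)C(C)(C)C)C[C@]1(C)O[Si](C)(C)C | intermediate
18 | (2S,4S)-4-[(tert-butyldimethylsilyl)oxy]-2-hydroxy-2,6,6-trimethylcyclohexan-1-one | O=C1C(C)(C)C[C@H](O[Si](C)(C)C(C)(C)C)C[C@]1(C)O | intermediate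
19 | ethynylmagnesium bromide | C#C[Mg]Br | starting material
20 | (1S,2R,5S)-5-[(tert-butyldimethylsilyl)oxy]-2-ethynyl-1,3,3-trimethylcyclohexane-1,2-diol | C#C[C@]1(O)C(C)(C)C[C@H](O[Si](C)(C)C(C)(C)C)C[C@]1(C)O | intermediate
21 | tert-butyl({(1S,3S,4R)-4-ethynyl-3,5,5-trimethyl-3,4-bis[(trimethylsilyl)oxy]cyclohexyl}oxy)dimethylsilane | C#C[C@]1(O[Si](C)(C)C)C(C)(C)C[C@H](O[Si](C)(C)C(C)(C)C)C[C@]1(C)O[Si](C)(C)C | intermediate
22 | dimethylzinc | C[Zn]C | starting material
23 | (E)-alkenylzirconocene chloride from 21 (Zr on C8; cyclopentadienyl ligands drawn σ-bonded) | Cl[Zr](/C=C/[C@]1(O[Si](C)(C)C)C(C)(C)C[C@H](O[Si](C)(C)C(C)(C)C)C[C@]1(C)O[Si](C)(C)C)(C1C=CC=C1)C1C=CC=C1 | intermediate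
24 | (E)-alkenylzinc bromide from 21 (Zn on C8) | Br[Zn]/C=C/[C@]1(O[Si](C)(C)C)C(C)(C)C[C@H](O[Si](C)(C)C(C)(C)C)C[C@]1(C)O[Si](C)(C)C | intermediate
25 | (9Z)-9-bromo-19-nor analogue of 26 (Br on C9, cis to C11) | CC1=C(C#C/C(C)=C/C=C/C(C)=C/C=C/C=C(C)/C=C/C=C(Br)/C=C/[C@]2(O[Si](C)(C)C)C(C)(C)C[C@H](O[Si](C)(C)C(C)(C)C)C[C@]2(C)O[Si](C)(C)C)C(C)(C)C[C@H](O[Si](C)(C)C(C)(C)C)C1 | intermediate
26 | 3,3'-bis-O-(tert-butyldimethylsilyl)-5,6-bis-O-(trimethylsilyl) ether of 27 | CC1=C(C#C/C(C)=C/C=C/C(C)=C/C=C/C=C(C)/C=C/C=C(C)/C=C/[C@]2(O[Si](C)(C)C)C(C)(C)C[C@H](O[Si](C)(C)C(C)(C)C)C[C@]2(C)O[Si](C)(C)C)C(C)(C)C[C@H](O[Si](C)(C)C(C)(C)C)C1 | intermediate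
27 | (3S,5S,6S,3'R)-7',8'-didehydro-5,6-dihydro-β,β-carotene-3,5,6,3'-tetrol | CC1=C(C#C/C(C)=C/C=C/C(C)=C/C=C/C=C(C)/C=C/C=C(C)/C=C/[C@]2(O)C(C)(C)C[C@H](O)C[C@]2(C)O)C(C)(C)C[C@H](O)C1 | target

**Step count**
Total: 15 steps. Longest linear sequence: 9 steps (steps 1, 2, 5, 6, 7, 8, 9, 14, 15 from 1; the same length from 5 through steps 3 and 4).

**Steps most likely to fail**

Step 14. What may go wrong: partial loss of the C9=C10 geometry in the methylation stage (isomerisation of the dienylpalladium species before reductive elimination), incomplete trans-selectivity of the first oxidative addition, or reduction of the polyene by surplus zirconium hydride. The fallback sets out from 21 and 15 and comes back to the route at 27. Alkyne 21 is deprotonated (n-BuLi, THF, −78 °C) and transmetalated with ZnBr2 to the alkynylzinc bromide F1. F1 undergoes the Pd(DPEphos)Cl2-catalysed trans-selective alkynylation of 15 to the (9Z)-9-bromo-7,8-didehydro compound F2; the same C8–C9 bond is formed, now as an sp–sp2 bond. Methylation of this 2-bromo-1-en-3-yne with Me2Zn and Pd(PtBu3)2, the substrate class for which retention is most secure, should give the 7,8-didehydro analogue of 26 F3. TBAF then gives the 7,8-didehydro tetrol F4. Hydroxyl-directed trans-hydroalumination (Red-Al, THF, 0 °C; aqueous work-up) should reduce only the C7≡C8 triple bond, which is propargylic to the C6 carbinol, to the E-alkene and give 27; the C7'≡C8' triple bond has no neighbouring hydroxyl and stays.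

Step 11. What may go wrong: poor facial selectivity of the enol-ether epoxidation (attack also on the face of the pseudoaxial C1 methyl), which would give the C5 epimer, or Baeyer–Villiger over-oxidation. The fallback sets out from 4 and comes back to the route at 20. Palladium-catalysed methoxycarbonylation of 4 (Pd(OAc)2, PPh3, CO, MeOH, Et3N, DMF) gives the methyl ester F5, and DIBAL-H gives the allylic alcohol F6. Sharpless epoxidation with Ti(OiPr)4, D-(−)-diethyl tartrate and TBHP places the oxirane by reagent control on the face anti to the silyloxy group and gives the epoxy alcohol F7. Parikh–Doering oxidation gives the epoxy aldehyde F8, and the Ohira–Bestmann reagent (K2CO3, MeOH) gives the epoxy alkyne F9. Acid-catalysed hydrolysis (cat. HClO4, THF/H2O, 0 °C) should open the oxirane at C5 with inversion, because C6 is neopentylic and carries the electron-poor ethynyl group, and gives 20.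

Step 6. What may go wrong: double olefination of the symmetrical dialdehyde and a statistical product mixture that is hard to separate. The fallback sets out from 9 and 8 and comes back to the route at 11. Dialdehyde 9 is treated with one equivalent of 2,2-dimethylpropane-1,3-diol (PPTS, benzene, Dean–Stark) to give the mono-acetal F10, which is separated from diacetal and unchanged 9. The carbanion 10 made from 8 (KHMDS, THF, −78 °C) then reacts with F10 in a 1:1 ratio to give the C25 acetal F11. Hydrolysis with PPTS in wet acetone frees 11.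

**Further compounds**
F1 | step 14 | alkynylzinc bromide from 21 | Br[Zn]C#C[C@]1(O[Si](C)(C)C)C(C)(C)C[C@H](O[Si](C)(C)C(C)(C)C)C[C@]1(C)O[Si](C)(C)C
F2 | step 14 | (9Z)-9-bromo-7,8-didehydro-19-nor analogue of 26 | CC1=C(C#C/C(C)=C/C=C/C(C)=C/C=C/C=C(C)/C=C/C=C(Br)/C#C[C@]2(O[Si](C)(C)C)C(C)(C)C[C@H](O[Si](C)(C)C(C)(C)C)C[C@]2(C)O[Si](C)(C)C)C(C)(C)C[C@H](O[Si](C)(C)C(C)(C)C)C1
F3 | step 14 | 7,8-didehydro analogue of 26 | CC1=C(C#C/C(C)=C/C=C/C(C)=C/C=C/C=C(C)/C=C/C=C(C)/C#C[C@]2(O[Si](C)(C)C)C(C)(C)C[C@H](O[Si](C)(C)C(C)(C)C)C[C@]2(C)O[Si](C)(C)C)C(C)(C)C[C@H](O[Si](C)(C)C(C)(C)C)C1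
F4 | step 14 | (3S,5S,6R,3'R)-7,8,7',8'-tetradehydro-5,6-dihydro-β,β-carotene-3,5,6,3'-tetrol | CC1=C(C#C/C(C)=C/C=C/C(C)=C/C=C/C=C(C)/C=C/C=C(C)/C#C[C@]2(O)C(C)(C)C[C@H](O)C[C@]2(C)O)C(C)(C)C[C@H](O)C1
F5 | step 11 | methyl (4R)-4-[(tert-butyldimethylsilyl)oxy]-2,6,6-trimethylcyclohex-1-ene-1-carboxylate | CC1=C(C(=O)OC)C(C)(C)C[C@H](O[Si](C)(C)C(C)(C)C)C1
F6 | step 11 | [(4R)-4-[(tert-butyldimethylsilyl)oxy]-2,6,6-trimethylcyclohex-1-en-1-yl]methanol | CC1=C(CO)C(C)(C)C[C@H](O[Si](C)(C)C(C)(C)C)C1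
F7 | step 11 | [(1R,4S,6R)-4-[(tert-butyldimethylsilyl)oxy]-2,2,6-trimethyl-7-oxabicyclo[4.1.0]heptan-1-yl]methanol (oxirane anti to the silyloxy group) | OC[C@]1(O2)C(C)(C)C[C@H](O[Si](C)(C)C(C)(C)C)C[C@]12C
F8 | step 11 | (1S,4S,6R)-4-[(tert-butyldimethylsilyl)oxy]-2,2,6-trimethyl-7-oxabicyclo[4.1.0]heptane-1-carbaldehyde (oxirane anti to the silyloxy group) | O=C[C@]1(O2)C(C)(C)C[C@H](O[Si](C)(C)C(C)(C)C)C[C@]12C
F9 | step 11 | tert-butyl{[(1R,3S,6R)-6-ethynyl-1,5,5-trimethyl-7-oxabicyclo[4.1.0]heptan-3-yl]oxy}dimethylsilane (oxirane anti to the silyloxy group) | C#C[C@]1(O2)C(C)(C)C[C@H](O[Si](C)(C)C(C)(C)C)C[C@]12C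
F10 | step 6 | (2E,4E,6E)-7-(5,5-dimethyl-1,3-dioxan-2-yl)-2-methylocta-2,4,6-trienal | O=C/C(C)=C/C=C/C=C(C)/C1OCC(C)(C)CO1
F11 | step 6 | 5,5-dimethyl-1,3-dioxane acetal of 11 | CC1=C(C#C/C(C)=C/C=C/C(C)=C/C=C/C=C(C)/C2OCC(C)(C)CO2)C(C)(C)C[C@H](O[Si](C)(C)C(C)(C)C)C1
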